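All runs come from a simulation for an exercise, and the scatter is random.

No rate constant was given for these flasks, so I built a clock out of the two earlier runs.

common to all: free monomer 0.15 M; initiator 0.75 mM
- grey: capture agent 4.2 mM; temperature 105 °C; run made earlier
- green: capture agent 6.6 mM; temperature 122 °C; run made earlier
- cedar: capture agent 3.00 mM; temperature 110 °C; time 2.5 d
- larch: capture agent 3.00 mM; temperature 135 °C; time 2.5 d

grey run (percent of the free monomer charged)

| time / d | monomer in chains / % |
|---|---|
| 0.250 | 0 |
| 0.833 | 3.3 |
| 1.25 | 6.3 |
| 2.00 | 13.8 |
| 3.00 | 24.4 |

green run (percent of the free monomer charged)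

| time / h | monomer in chains / % |
|---|---|
| 8.00 | 5.0 |
| 15.0 | 14.2 |
| 20.0 | 18.5 |
| 30.0 | 28.1 |
| 40.0 | 34.5 |

(readings scatter by 0.5 percentage points)

- a reading or a percentage of monomer in chains counts all its forms, free or not

- which flask leads in amount of monomer in chains, in percent of the free monomer charged ("all alike" within 1.5 percentage points) (cedar / larch / all alike)
- how much monomer in chains is there at the end, in percent of the free monomer charged: cedar
- how much monomer in chains is there at the end, in percent of the free monomer charged: larch

Between its last two readings, grey lost free monomer with a pseudo-first-order rate constant of 0.131 /d, which is a lifetime of 7.63 d. A lifetime is the time in which what is left falls by the factor e, so counting lifetimes gives the part left. By its last reading grey had run 0.280 of them.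

Temperature came next. Green reached grey's last reading of 24.4 % after about 26.1 h where grey took 3.00 d, so its clock ran 2.75 times as fast. Between 105 °C and 122 °C that ratio gives an apparent activation energy, my clock energy, of 74.0 kJ/mol. It is a reading, and it carries a second difference too, since c(capture agent) was 6.6 mM in green against 4.2 mM in grey.

With it I turned each flask's time into grey days. Cedar's 2.5 d at 110 °C counted as 3.40 d, and larch's at 135 °C as 14.1 d. Running on from grey's last reading at its late rate, I reckoned 28.3 % for cedar and 82.4 % for larch. Larch's count lay beyond grey's last reading, though. The same count on green's last reading gives 38.6 %, more than the 34.5 % read there, so I took my larch figure as a high one.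

The forecast also chose larch, with cedar at 29 % (23 % to 36 %) and larch at 48 % (35 % to 62 %), and of that flask it said “Larch starts fastest but tails off early”. On larch, then, it parted from my count.

The flasks gave 33.5 % in cedar and 75.3 % in larch, crystals included, so larch led. Larch ended above the forecast's high end and below my count.

    free monomer + initiator → living end + monomer in chains (k = 1.60 × 10⁻⁵ /M/s, Ea = 115 kJ/mol)
    free monomer + living end → monomer in chains + living end, rate k2*[living end]*[free monomer] (k = 0.0180 /M/s, Ea = 69.0 kJ/mol)
    crystals ⇌ monomer in chains, rate k3*(cs3 - [monomer in chains]) while solid is left; crystals form when [monomer in chains] > cs3 (solubility = 0.0870 M, k = 6.30 × 10⁻⁴ /s)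
    living end + capture agent → trapped intermediate (k = 0.00190 /M/s, Ea = 94.0 kJ/mol)
    (constants at 110 °C)

The same flask as cedar, run at 95 °C, counted as 1.32 d on grey's clock. That falls between grey's readings at 1.25 d and 2.00 d, and reading across gave me 6.99 %. At 2.50 d that neighbouring flask held 5.93 % monomer in chains.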